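**Retrosynthetic overview**

- The strategy rests on one feature of the target: ring B is bonded to C3 of the pyranone ring C (the C3–C1' bond), next to the unsubstituted C2–H, and not to C2 where chalcone and flavanone chemistry would put it.
- The C6 prenyl group is disconnected last, to a 5-O-(1,1-dimethylallyl) ether (ortho-Claisen, C6–C bond) of a 7,4'-bis-silylated 5-hydroxyisoflavone; the alkene is introduced only after the thallium oxidation, which it would not survive.
- The isoflavone core is disconnected at C3–C1' and O1–C2 to a benzyl-protected 2'-hydroxychalcone: oxidative 1,2-shift of ring B from the β- to the α-carbon, then closure of ring C. Ring C is the only ring formed; rings A and B are bought.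
- The chalcone comes from a Claisen–Schmidt condensation of 2,4-di-O-benzyl phloroacetophenone with 4-(benzyloxy)-3-(3-hydroxy-3-methylbutyl)benzaldehyde.
- The aldehyde comes from dihydrocoumarin: double MeMgBr addition, para-bromination, O-benzylation, Br/Li exchange and formylation.

Key step: step 7

Remark on the chemistry: the target has no stereocentre and no stereogenic alkene, so the only geometric element in the route is the E-alkene of the chalcone, which is set thermodynamically. 2,4,6-Trihydroxyacetophenone is assumed to be used dried from its commercial monohydrate.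

**Route**

Step 1
Reactants: 1 dihydrocoumarin (chroman-2-one); 2 methylmagnesium bromide
Product: 4 2-(3-hydroxy-3-methylbutyl)phenol, via bromomagnesium 2-(3-oxobutyl)phenolate 3 (not isolated)
Conditions: MeMgBr (3.2 equiv), THF, 0 °C to rt; aq NH4Cl
Reagents that add atoms: methylmagnesium bromide, C[Mg]Br
Why: Double Grignard addition to the aryl lactone: the first equivalent opens the ring to the methyl ketone phenolate 3 and the second adds to the ketone to give the tertiary alcohol.

Step 2
Reactants: 4 2-(3-hydroxy-3-methylbutyl)phenol; 5 N-bromosuccinimide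
Product: 6 4-bromo-2-(3-hydroxy-3-methylbutyl)phenol
Conditions: NBS (1.0 equiv), MeCN, 0 °C
Reagents that add atoms: N-bromosuccinimide, O=C1CCC(=O)N1Br
Why: Electrophilic aromatic bromination of a phenol with NBS in a polar solvent should go para to the hydroxyl, one ortho position being blocked by the side chain, and the neutral conditions spare the tertiary alcohol.

Step 3
Reactants: 6 4-bromo-2-(3-hydroxy-3-methylbutyl)phenol; 7 benzyl bromide
Product: 8 4-[2-(benzyloxy)-5-bromophenyl]-2-methylbutan-2-ol
Conditions: BnBr (1.1 equiv), K2CO3, acetone, reflux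
Reagents that add atoms: benzyl bromide, BrCc1ccccc1
Why: Williamson ether synthesis in which K2CO3 deprotonates only the phenol, so the tertiary alcohol should stay free.

Step 4
Reactants: 8 4-[2-(benzyloxy)-5-bromophenyl]-2-methylbutan-2-ol; 9 N,N-dimethylformamide
Product: 11 4-(benzyloxy)-3-(3-hydroxy-3-methylbutyl)benzaldehyde, via lithium 4-[2-(benzyloxy)-5-lithiophenyl]-2-methylbutan-2-olate 10 (not isolated)
Conditions: n-BuLi (2.2 equiv), THF, −78 °C; DMF, −78 °C to rt; H2O
Reagents that add atoms: N,N-dimethylformamide, CN(C)C=O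
Why: The first equivalent of n-BuLi forms the lithium alkoxide and the second performs bromine–lithium exchange; Bouveault-type formylation of the aryllithium with DMF and hydrolysis of the hemiaminal salt then give the aldehyde.

Step 5
Reactants: 12 2,4,6-trihydroxyacetophenone; 7 benzyl bromide
Product: 13 1-[2,4-bis(benzyloxy)-6-hydroxyphenyl]ethan-1-one
Conditions: BnBr (2.1 equiv), K2CO3, DMF, rt
Reagents that add atoms: benzyl bromide, BrCc1ccccc1
Why: Williamson etherification that should stop at the dibenzyl ether, because the remaining ortho-hydroxyl is held in a hydrogen bond to the acetyl carbonyl and is the least nucleophilic.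

Step 6
Reactants: 13 1-[2,4-bis(benzyloxy)-6-hydroxyphenyl]ethan-1-one; 11 4-(benzyloxy)-3-(3-hydroxy-3-methylbutyl)benzaldehyde
Product: 14 (E)-1-[2,4-bis(benzyloxy)-6-hydroxyphenyl]-3-[4-(benzyloxy)-3-(3-hydroxy-3-methylbutyl)phenyl]prop-2-en-1-one
Conditions: KOH, EtOH/H2O, rt; aq NH4Cl
Reagents that add atoms: none
Why: Claisen–Schmidt condensation of a methyl ketone with a non-enolisable aldehyde; E1cB dehydration should give the conjugated E-enone, and the 6'-benzyloxy group disfavours flavanone closure.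

Step 7
Reactants: 14 (E)-1-[2,4-bis(benzyloxy)-6-hydroxyphenyl]-3-[4-(benzyloxy)-3-(3-hydroxy-3-methylbutyl)phenyl]prop-2-en-1-one
Product: 16 5,7-bis(benzyloxy)-3-[4-(benzyloxy)-3-(3-hydroxy-3-methylbutyl)phenyl]-4H-chromen-4-one, via 1-[2,4-bis(benzyloxy)-6-hydroxyphenyl]-2-[4-(benzyloxy)-3-(3-hydroxy-3-methylbutyl)phenyl]-3,3-dimethoxypropan-1-one 15 (not isolated)
Conditions: Tl(NO3)3·3H2O (1.2 equiv), MeOH/CH2Cl2, rt; filter; then 1 M aq HCl, MeOH/THF, 45 °C
Reagents that add atoms: none
Why: Trivalent thallium adds as an electrophile to the enone alkene while methanol enters at the benzylic β-carbon, and heterolysis of the weak C–Tl bond with loss of monovalent thallium is driven by a 1,2-shift of ring B from the β- to the α-carbon through a phenonium ion, which forms the C3–C1' bond and leaves a methoxy-stabilised cation that methanol traps as dimethyl acetal 15. The closest known reaction type is the thallium nitrate oxidative rearrangement of 2'-hydroxychalcones to isoflavones. Ring C, the only ring closed, should form when mild acid ionises the acetal and the free 2'-hydroxyl adds to the oxocarbenium carbon in a 6-exo-trig closure (O1–C2 bond), after which loss of the second methanol across C2–C3 gives the pyranone. No stereocentre is created, since the racemic centre of 15 is destroyed in the elimination. The step needs aryl migration to outrun aurone and flavone formation and needs the tertiary alcohol to survive the acid; the para-benzyloxy group gives ring B a high migratory aptitude, excess methanol intercepts the cations, and the all-benzyl protection allows a mild acid stage in which the capped 4'-oxygen cannot close a chroman onto the side chain.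

Step 8
Reactants: 16 5,7-bis(benzyloxy)-3-[4-(benzyloxy)-3-(3-hydroxy-3-methylbutyl)phenyl]-4H-chromen-4-one
Product: 17 5,7-dihydroxy-3-[4-hydroxy-3-(3-hydroxy-3-methylbutyl)phenyl]-4H-chromen-4-one
Conditions: H2 (1 atm), 10% Pd/C, THF/MeOH, rt, stopped after uptake of three equivalents
Reagents that add atoms: none
Why: Hydrogenolysis of benzyl aryl ethers over Pd/C should be much faster than reduction of the C2=C3 bond of the chromone, and the tertiary alcohol is not benzylic and is untouched.

Step 9
Reactants: 17 5,7-dihydroxy-3-[4-hydroxy-3-(3-hydroxy-3-methylbutyl)phenyl]-4H-chromen-4-one; 18 tert-butyldimethylsilyl chloride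
Product: 19 7-[(tert-butyldimethylsilyl)oxy]-3-[4-[(tert-butyldimethylsilyl)oxy]-3-(3-hydroxy-3-methylbutyl)phenyl]-5-hydroxy-4H-chromen-4-one
Conditions: TBSCl (2.2 equiv), imidazole, DMF, 0 °C to rt
Reagents that add atoms: tert-butyldimethylsilyl chloride, CC(C)(C)[Si](C)(C)Cl
Why: Phenol silylation should stop at the 7- and 4'-oxygens, because the 5-hydroxyl is locked in a hydrogen bond to C4=O and the tertiary alcohol is too hindered for TBSCl/imidazole; silyl ethers are chosen so that the final deprotection needs fluoride, not acid.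

Step 10
Reactants: 20 2-methylbut-3-en-2-ol; 21 di-tert-butyl dicarbonate
Product: 23 tert-butyl 2-methylbut-3-en-2-yl carbonate, via lithium 2-methylbut-3-en-2-olate 22 (not isolated)
Conditions: n-BuLi (1.0 equiv), THF, −78 °C; Boc2O, −78 °C to rt
Reagents that add atoms: di-tert-butyl dicarbonate, CC(C)(C)OC(=O)OC(=O)OC(C)(C)C
Why: Acylation of the lithium tert-alkoxide with the anhydride gives the mixed carbonate, the standard activation of a tertiary allylic alcohol for palladium π-allyl chemistry.

Step 11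
Reactants: 19 7-[(tert-butyldimethylsilyl)oxy]-3-[4-[(tert-butyldimethylsilyl)oxy]-3-(3-hydroxy-3-methylbutyl)phenyl]-5-hydroxy-4H-chromen-4-one; 23 tert-butyl 2-methylbut-3-en-2-yl carbonate
Product: 24 7-[(tert-butyldimethylsilyl)oxy]-3-[4-[(tert-butyldimethylsilyl)oxy]-3-(3-hydroxy-3-methylbutyl)phenyl]-5-[(2-methylbut-3-en-2-yl)oxy]-4H-chromen-4-one
Conditions: Pd(PPh3)4 (5 mol%), 23 (1.5 equiv), THF, 0 °C, short reaction time
Reagents that add atoms: tert-butyl 2-methylbut-3-en-2-yl carbonate, C=CC(C)(C)OC(=O)OC(C)(C)C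
Why: Tsuji–Trost decarboxylative O-allylation: zerovalent palladium ionises the carbonate to a 1,1-dimethyl-π-allyl complex, the tert-butoxide released with CO2 deprotonates the 5-hydroxyl, and the phenoxide should attack the more substituted allyl terminus under kinetic control to give the tertiary aryl ether.

Step 12
Reactants: 24 7-[(tert-butyldimethylsilyl)oxy]-3-[4-[(tert-butyldimethylsilyl)oxy]-3-(3-hydroxy-3-methylbutyl)phenyl]-5-[(2-methylbut-3-en-2-yl)oxy]-4H-chromen-4-one
Product: 26 7-[(tert-butyldimethylsilyl)oxy]-3-[4-[(tert-butyldimethylsilyl)oxy]-3-(3-hydroxy-3-methylbutyl)phenyl]-5-hydroxy-6-(3-methylbut-2-en-1-yl)-4H-chromen-4-one, via 7-[(tert-butyldimethylsilyl)oxy]-3-[4-[(tert-butyldimethylsilyl)oxy]-3-(3-hydroxy-3-methylbutyl)phenyl]-6-(3-methylbut-2-en-1-yl)-4H-chromene-4,5(6H)-dione 25 (not isolated)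
Conditions: PhNEt2, 130 °C, base-washed glassware
Reagents that add atoms: none
Why: Aromatic ortho-Claisen [3,3]-sigmatropic rearrangement: C6 is the only free position ortho to O5 (the other is the ring-fusion carbon C4a), the allyl unit is inverted so the 1,1-dimethylallyl ether delivers a 3-methylbut-2-enyl group, and tautomerisation of dienone 25 restores the chelated 5-hydroxyl.

Step 13
Reactants: 26 7-[(tert-butyldimethylsilyl)oxy]-3-[4-[(tert-butyldimethylsilyl)oxy]-3-(3-hydroxy-3-methylbutyl)phenyl]-5-hydroxy-6-(3-methylbut-2-en-1-yl)-4H-chromen-4-one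
Product: 27 Coloratanin A, 5,7-dihydroxy-3-[4-hydroxy-3-(3-hydroxy-3-methylbutyl)phenyl]-6-(3-methylbut-2-en-1-yl)-4H-chromen-4-one
Conditions: Bu4NF (2.2 equiv), AcOH (2.2 equiv), THF, 0 °C
Reagents that add atoms: none
Why: Fluoride cleavage of the two aryl silyl ethers, buffered with acetic acid, so that the prenyl alkene and the tertiary alcohol see no acid able to close chromans and the chromone sees no strong base.

**Compound list**

1 | dihydrocoumarin (chroman-2-one) | O=C1CCc2ccccc2O1 | starting material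
2 | methylmagnesium bromide | C[Mg]Br | starting material
3 | bromomagnesium 2-(3-oxobutyl)phenolate | CC(=O)CCc1ccccc1O[Mg]Br | intermediate
4 | 2-(3-hydroxy-3-methylbutyl)phenol | CC(C)(O)CCc1ccccc1O | intermediate
5 | N-bromosuccinimide | O=C1CCC(=O)N1Br | starting material
6 | 4-bromo-2-(3-hydroxy-3-methylbutyl)phenol | CC(C)(O)CCc1cc(Br)ccc1O | intermediate
7 | benzyl bromide | BrCc1ccccc1 | starting material
8 | 4-[2-(benzyloxy)-5-bromophenyl]-2-methylbutan-2-ol | CC(C)(O)CCc1cc(Br)ccc1OCc1ccccc1 | intermediate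
9 | N,N-dimethylformamide | CN(C)C=O | starting material
10 | lithium 4-[2-(benzyloxy)-5-lithiophenyl]-2-methylbutan-2-olate | CC(C)(O[Li])CCc1cc([Li])ccc1OCc1ccccc1 | intermediate
11 | 4-(benzyloxy)-3-(3-hydroxy-3-methylbutyl)benzaldehyde | CC(C)(O)CCc1cc(C=O)ccc1OCc1ccccc1 | intermediate
12 | 2,4,6-trihydroxyacetophenone | CC(=O)c1c(O)cc(O)cc1O | starting material
13 | 1-[2,4-bis(benzyloxy)-6-hydroxyphenyl]ethan-1-one | CC(=O)c1c(O)cc(OCc2ccccc2)cc1OCc1ccccc1 | intermediate
14 | (E)-1-[2,4-bis(benzyloxy)-6-hydroxyphenyl]-3-[4-(benzyloxy)-3-(3-hydroxy-3-methylbutyl)phenyl]prop-2-en-1-one | O=C(/C=C/c1ccc(OCc2ccccc2)c(CCC(C)(C)O)c1)c1c(O)cc(OCc2ccccc2)cc1OCc1ccccc1 | intermediate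
15 | 1-[2,4-bis(benzyloxy)-6-hydroxyphenyl]-2-[4-(benzyloxy)-3-(3-hydroxy-3-methylbutyl)phenyl]-3,3-dimethoxypropan-1-one (racemic) | COC(OC)C(C(=O)c1c(O)cc(OCc2ccccc2)cc1OCc1ccccc1)c1ccc(OCc2ccccc2)c(CCC(C)(C)O)c1 | intermediate
16 | 5,7-bis(benzyloxy)-3-[4-(benzyloxy)-3-(3-hydroxy-3-methylbutyl)phenyl]-4H-chromen-4-one | O=c1c(-c2ccc(OCc3ccccc3)c(CCC(C)(C)O)c2)coc2cc(OCc3ccccc3)cc(OCc3ccccc3)c12 | intermediate
17 | 5,7-dihydroxy-3-[4-hydroxy-3-(3-hydroxy-3-methylbutyl)phenyl]-4H-chromen-4-one | CC(C)(O)CCc1cc(-c2coc3cc(O)cc(O)c3c2=O)ccc1O | intermediate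
18 | tert-butyldimethylsilyl chloride | CC(C)(C)[Si](C)(C)Cl | starting material
19 | 7-[(tert-butyldimethylsilyl)oxy]-3-[4-[(tert-butyldimethylsilyl)oxy]-3-(3-hydroxy-3-methylbutyl)phenyl]-5-hydroxy-4H-chromen-4-one | CC(C)(O)CCc1cc(-c2coc3cc(O[Si](C)(C)C(C)(C)C)cc(O)c3c2=O)ccc1O[Si](C)(C)C(C)(C)C | intermediate
20 | 2-methylbut-3-en-2-ol | C=CC(C)(C)O | starting material
21 | di-tert-butyl dicarbonate | CC(C)(C)OC(=O)OC(=O)OC(C)(C)C | starting material
22 | lithium 2-methylbut-3-en-2-olate | C=CC(C)(C)O[Li] | intermediate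
23 | tert-butyl 2-methylbut-3-en-2-yl carbonate | C=CC(C)(C)OC(=O)OC(C)(C)C | intermediate
24 | 7-[(tert-butyldimethylsilyl)oxy]-3-[4-[(tert-butyldimethylsilyl)oxy]-3-(3-hydroxy-3-methylbutyl)phenyl]-5-[(2-methylbut-3-en-2-yl)oxy]-4H-chromen-4-one | C=CC(C)(C)Oc1cc(O[Si](C)(C)C(C)(C)C)cc2occ(-c3ccc(O[Si](C)(C)C(C)(C)C)c(CCC(C)(C)O)c3)c(=O)c12 | intermediate
25 | 7-[(tert-butyldimethylsilyl)oxy]-3-[4-[(tert-butyldimethylsilyl)oxy]-3-(3-hydroxy-3-methylbutyl)phenyl]-6-(3-methylbut-2-en-1-yl)-4H-chromene-4,5(6H)-dione (racemic at C6) | CC(C)=CCC1C(=O)C2=C(C=C1O[Si](C)(C)C(C)(C)C)OC=C(c1ccc(O[Si](C)(C)C(C)(C)C)c(CCC(C)(C)O)c1)C2=O | intermediate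
26 | 7-[(tert-butyldimethylsilyl)oxy]-3-[4-[(tert-butyldimethylsilyl)oxy]-3-(3-hydroxy-3-methylbutyl)phenyl]-5-hydroxy-6-(3-methylbut-2-en-1-yl)-4H-chromen-4-one | CC(C)=CCc1c(O[Si](C)(C)C(C)(C)C)cc2occ(-c3ccc(O[Si](C)(C)C(C)(C)C)c(CCC(C)(C)O)c3)c(=O)c2c1O | intermediate
27 | Coloratanin A, 5,7-dihydroxy-3-[4-hydroxy-3-(3-hydroxy-3-methylbutyl)phenyl]-6-(3-methylbut-2-en-1-yl)-4H-chromen-4-one | CC(C)=CCc1c(O)cc2occ(-c3ccc(O)c(CCC(C)(C)O)c3)c(=O)c2c1O | target

**Step count**

Total steps: 13. Longest linear sequence: 11 steps (steps 1–4, 6–9, 11–13); steps 5 and 10 are side branches.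

**Steps most likely to fail**

Step 7. The aryl shift may lose out to attack of the 2'-hydroxyl on the α- or β-carbon (aurone or flavone formation), or the acid closure may ionise the tertiary alcohol (dehydration or methyl ether formation). Fallback: ring C would be closed first and ring B attached by cross-coupling. The fallback sets out from acetophenone 13 and bromide 8 and comes back to the route at isoflavone 16. Compound 13 would be heated with N,N-dimethylformamide dimethyl acetal in toluene at 90 °C to give the enaminone (E)-1-[2,4-bis(benzyloxy)-6-hydroxyphenyl]-3-(dimethylamino)prop-2-en-1-one F1. Treatment of F1 with I2 in MeOH/CHCl3 at rt would close ring C with iodination at C3 and give 5,7-bis(benzyloxy)-3-iodo-4H-chromen-4-one F2. Separately, bromide 8 would be borylated with B2pin2, Pd(dppf)Cl2 and KOAc in dioxane at 85 °C to 4-[2-(benzyloxy)-5-(4,4,5,5-tetramethyl-1,3,2-dioxaborolan-2-yl)phenyl]-2-methylbutan-2-ol F3. Suzuki–Miyaura coupling of F2 with F3 under Pd(PPh3)4 and K2CO3 in dioxane/H2O at 80 °C would then give isoflavone 16.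

Step 11. Zerovalent palladium may re-ionise the tertiary aryl ether and isomerise it to the linear prenyl ether, which would send the allyl group to C8 on heating, or the hydrogen-bonded 5-hydroxyl may react too slowly. Fallback: the tertiary ether would be built as an alkyne and then reduced. The fallback sets out from 19 and comes back to the route at ether 24. Copper-catalysed propargylation of 19 with 3-chloro-3-methylbut-1-yne, catalytic CuCl2·2H2O and DBU in MeCN at 0 °C should give 7-[(tert-butyldimethylsilyl)oxy]-3-[4-[(tert-butyldimethylsilyl)oxy]-3-(3-hydroxy-3-methylbutyl)phenyl]-5-[(2-methylbut-3-yn-2-yl)oxy]-4H-chromen-4-one F4. Semi-hydrogenation of F4 with H2 over Pd/CaCO3 poisoned with Pb(OAc)2, with quinoline in EtOAc at rt, would then give ether 24.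

Step 12. The tertiary ether may fragment with loss of isoprene back to 19, or the dienone may undergo a further Cope shift toward C8 before it tautomerises. Fallback: the C6–prenyl bond would be made by halogenation and cross-coupling instead of a sigmatropic shift. The fallback sets out from 19, bypasses 24 and comes back to the route at 26. Iodination of 19 directed by the free 5-hydroxyl, with benzyltrimethylammonium dichloroiodate and CaCO3 in CH2Cl2/MeOH at rt, should give 7-[(tert-butyldimethylsilyl)oxy]-3-[4-[(tert-butyldimethylsilyl)oxy]-3-(3-hydroxy-3-methylbutyl)phenyl]-5-hydroxy-6-iodo-4H-chromen-4-one F5. Stille coupling of F5 with tributyl(3-methylbut-2-en-1-yl)stannane under Pd(PPh3)4 in DMF at 80 °C would then give 26.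

**Further compounds**

F1 | step 7 | (E)-1-[2,4-bis(benzyloxy)-6-hydroxyphenyl]-3-(dimethylamino)prop-2-en-1-one | CN(C)/C=C/C(=O)c1c(O)cc(OCc2ccccc2)cc1OCc1ccccc1
F2 | step 7 | 5,7-bis(benzyloxy)-3-iodo-4H-chromen-4-one | O=c1c(I)coc2cc(OCc3ccccc3)cc(OCc3ccccc3)c12
F3 | step 7 | 4-[2-(benzyloxy)-5-(4,4,5,5-tetramethyl-1,3,2-dioxaborolan-2-yl)phenyl]-2-methylbutan-2-ol | CC(C)(O)CCc1cc(B2OC(C)(C)C(C)(C)O2)ccc1OCc1ccccc1
F4 | step 11 | 7-[(tert-butyldimethylsilyl)oxy]-3-[4-[(tert-butyldimethylsilyl)oxy]-3-(3-hydroxy-3-methylbutyl)phenyl]-5-[(2-methylbut-3-yn-2-yl)oxy]-4H-chromen-4-one | C#CC(C)(C)Oc1cc(O[Si](C)(C)C(C)(C)C)cc2occ(-c3ccc(O[Si](C)(C)C(C)(C)C)c(CCC(C)(C)O)c3)c(=O)c12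
F5 | step 12 | 7-[(tert-butyldimethylsilyl)oxy]-3-[4-[(tert-butyldimethylsilyl)oxy]-3-(3-hydroxy-3-methylbutyl)phenyl]-5-hydroxy-6-iodo-4H-chromen-4-one | CC(C)(O)CCc1cc(-c2coc3cc(O[Si](C)(C)C(C)(C)C)c(I)c(O)c3c2=O)ccc1O[Si](C)(C)C(C)(C)C
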